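The readings stem from a simulated flask with made-up constants, noise included.

If more solid reagent meant faster target, the spring run, charged with 18 mM, would pull steadily ahead of the dawn run, charged with 12 mM.

the same everywhere: starting material 22 mM

| flask | solid reagent | remark | time |
|---|---|---|---|
| dawn | 12 mM | run made earlier |  |
| spring | 18 mM | run made earlier |  |
| flask | 24.2 mM |  | 30 min |

- dawn (time / min: target / %): 1.33: 1.0; 3.00: 1.9; 8.00: 9.3; 20.0: 22.5
- spring (time / min: target / %): 1.33: 0.2; 3.00: 1.8; 8.00: 7.5; 20.0: 23.9

(each reading ± 0.5 percentage points)

1. amount of target at 30 min, in percent of the starting material charged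
2. concentration of partner in solution at 30 min, in percent of saturation

But at 8.00 min the dawn run leads, 9.3% against 7.5%, and at 20.0 min the spring run leads, 23.9% against 22.5%, so the gaps show no direction. We therefore freeze partner: we take its concentration as constant, held near saturation by undissolved solid, and treat both runs as one curve. On that curve the readings after the first minutes look nearly straight, so we carry one quantity, the growth slope g, the rise of target per minute as a fraction of the starting material charged. The mean readings are 1.85% at 3.00 min and 23.2% at 20.0 min, so g is 0.0126 min⁻¹. Carried on to 30 min, our line gives 35.8%. If each target takes one partner, that target takes 7.87 mM of partner, less than the 24.2 mM of solid reagent charged, so we expect solid to remain and partner to stay just below saturation, though the readings give no figure.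

The forecast says 34% (30% to 38%) of target, lower than our line, and partner at 92% (75% to 99.5%) of saturation, holding that “the solid loading does not set the rate”.

The flask gives 33.5% of target, with partner at 99.1% of saturation.

    starting material → intermediate A (k = 0.130 min⁻¹)
    starting material + partner → side product A (k = 1.10 M⁻¹ min⁻¹)
    starting material ⇌ intermediate B (K = 1.00, k = 0.190 min⁻¹)
    partner + intermediate A → target (k = 5.90 M⁻¹ min⁻¹)
    intermediate B → side product B (k = 0.0380 min⁻¹)
    starting material → side product B (k = 0.0780 min⁻¹)
    solid reagent ⇌ partner, rate k7*(cs7 - [partner]) while solid is left; crystals form when [partner] > cs7 (solubility = 8.00 mM, k = 2.60 min⁻¹)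

In the flask, partner stands at 7.89 mM at 3.00 min and 7.93 mM at 30.0 min, but between 15.0 min and 30 min target rises on average at 0.0107 min⁻¹, less than g, and our line ends 2.3 percentage points high. The neighbouring flask has the same charge and is read at 8.0 min. From the mean at 3.00 min, g gives 8.15%, and that flask shows 8.03% of target, with partner at 7.87 mM.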